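**Retrosynthetic overview**
1. The target is two hexasubstituted phloroglucinol rings joined by one CH2. Ring A (butanoyl, methoxy para to it) is carried from 2,4,6-trimethoxytoluene as its trimethyl ether; ring B is built from open-chain atoms.
2. Feature used: ring B carries C1′ (bridging CH2), C2′ (OH), C3′ (CH3), C4′ (OH), C5′ (acetyl), C6′ (OH), so oxygen sits on C2′, C4′ and C6′. Cutting C2′–C3′ and C4′–C5′ gives a 3-ethoxy vinylketene (C1′, C2′, C5′, C6′, stored as cyclobutenone 12) and 1-siloxypropyne 16 (C3′, C4′).
3. Cyclobutenone 12 comes from the ketene of the ring A 3-arylpropanoyl chloride and ethoxyacetylene; the acid comes from ketone 3 by formylation and a one-pot two-carbon extension.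
4. After the benzannulation: desilylation, C-acetylation at C5′ (the only aromatic C–H), then BCl3 cleavage of the three ethers that flank the two ketones; the ring A methoxy para to the butanoyl group stays.
5. Ring order: ring A is bought, the four-membered ring is made in step 4, ring B in step 6.

Key step: step 6

Remark: the target has no stereocentre, so cyclobutenone 12 is made and used as the racemate; ring A is taken from the commercial trimethyl ether 1, which makes an O-methylation step unnecessary.

**Route**

Step 1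
Reactants: 1 2,4,6-trimethoxytoluene; 2 butyryl chloride
Product: 3 1-(2,4,6-trimethoxy-3-methylphenyl)butan-1-one
Conditions: AlCl3 (1.1 equiv), CH2Cl2, −10 → 0 °C; cold 1 M HCl
Reagents that add atoms: none
Why: Friedel–Crafts acylation: the two open ring positions of 1 are equivalent and strongly activated, the first acyl group blocks a second acylation, and the low temperature keeps AlCl3 from cleaving a methoxy group.

Step 2
Reactants: 3 1-(2,4,6-trimethoxy-3-methylphenyl)butan-1-one
Product: 4 3-butanoyl-2,4,6-trimethoxy-5-methylbenzaldehyde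
Conditions: Cl2CHOMe (1.5 equiv), TiCl4 (2.2 equiv), CH2Cl2, −78 → 0 °C; H2O
Reagents that add atoms: dichloromethyl methyl ether COC(Cl)Cl; water O
Why: Rieche formylation: the last ring A C–H is ortho to two methoxy groups, para to the third and meta to the ketone, so the electrophile can only enter there, and hydrolysis of the α-chloro ether gives the aldehyde.

Step 3
Reactants: 4 3-butanoyl-2,4,6-trimethoxy-5-methylbenzaldehyde; 5 Meldrum's acid (2,2-dimethyl-1,3-dioxane-4,6-dione)
Product: 8 3-(3-butanoyl-2,4,6-trimethoxy-5-methylphenyl)propanoic acid, via arylidene Meldrum's acid 6 (not isolated), via benzyl Meldrum's acid 7 (not isolated)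
Conditions: HCO2H/Et3N (5:2), 100 °C; then aq. HCl
Reagents that add atoms: none
Why: Knoevenagel condensation followed in the same pot by formate conjugate reduction of the arylidene malonate and by hydrolysis with decarboxylation (reductive alkylation of Meldrum's acid); formate without a transition metal leaves the hindered aryl ketone alone.

Step 4
Reactants: 8 3-(3-butanoyl-2,4,6-trimethoxy-5-methylphenyl)propanoic acid; 9 ethoxyacetylene
Product: 12 rac-4-(3-butanoyl-2,4,6-trimethoxy-5-methylbenzyl)-3-ethoxycyclobut-2-en-1-one, via acid chloride 10 (not isolated), via aldoketene 11 (not isolated)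
Conditions: (COCl)2, DMF (cat.), CH2Cl2, 0 °C → rt, evaporate; then 9 (3 equiv), Et2O, 0 °C → rt, Et3N (1.3 equiv) added slowly
Reagents that add atoms: none
Why: Acid chloride formation, amine dehydrochlorination to the aldoketene and ketene–ynol ether [2+2] cycloaddition: the nucleophilic terminal carbon of ethoxyacetylene bonds to the ketene carbonyl carbon, which places OEt at C3 and the ring A benzyl group on the sp3 carbon C4, formed as a racemate with no control needed.

Step 5
Reactants: 13 ethyl acetate
Product: 16 triisopropyl(prop-1-yn-1-yloxy)silane, via dibromo enolate 14 (not isolated), via lithium ynolate 15 (not isolated)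
Conditions: CH2Br2, lithium 2,2,6,6-tetramethylpiperidide (2.2 equiv), THF, −78 °C; n-BuLi, −78 °C → rt; iPr3SiCl, 0 °C
Reagents that add atoms: dibromomethane BrCBr; triisopropylsilyl chloride CC(C)[Si](Cl)(C(C)C)C(C)C
Why: Kowalski ester homologation to an ynolate: acylation of LiCHBr2, bromine–lithium exchange on enolate 14 and 1,2-shift of the methyl group give 15, which the bulky chlorosilane traps on oxygen as a distillable silyl ynol ether.

Step 6
Reactants: 12 rac-4-(3-butanoyl-2,4,6-trimethoxy-5-methylbenzyl)-3-ethoxycyclobut-2-en-1-one; 16 triisopropyl(prop-1-yn-1-yloxy)silane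
Product: 21 1-[3-[6-ethoxy-2-hydroxy-3-methyl-4-(triisopropylsilyloxy)benzyl]-2,4,6-trimethoxy-5-methylphenyl]butan-1-one, via vinylketene 17 (not isolated), via vinylcyclobutenone 18 (not isolated), via dienylketene 19 (not isolated), via cyclohexadienone 20 (not isolated)
Conditions: 16 (2 equiv), toluene, 80 → 110 °C, sealed tube, argon
Reagents that add atoms: none
Why: Heating opens 12 by four-electron conrotatory ring opening, the benzyl group turning outward, to the 3-ethoxy vinylketene 17; its ketene C=C adds ynol ether 16 in a [2+2] cycloaddition (C2′–C3′ and C4′–C5′ bonds) to give vinylcyclobutenone 18, which opens again to dienylketene 19. Ring B then closes by six-electron disrotatory electrocyclization of 19 (C1′–C2′ bond, the former ketene carbon joining the benzyl-bearing alkene terminus) to dienone 20, and tautomerization gives phenol 21. The closest known reaction is the Danheiser benzannulation of cyclobutenones with siloxyalkynes, which delivers resorcinol monosilyl ethers; a 3-alkoxy-4-alkyl cyclobutenone is a little-used partner within that class. No stereocentre is formed, and the racemic centre of 12 is lost on aromatization. The step needs regiocontrol in the ketene–alkyne addition: the polarized siloxyalkyne attacks the ketene carbonyl carbon through its methyl-bearing carbon, which puts the methyl group at C3′ next to the new C2′ hydroxyl and the siloxy group at C4′. The medium is neutral, so the ring A ketone and methyl ethers should stay untouched, and the excess of 16 should keep 17 from dimerizing.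

Step 7
Reactants: 21 1-[3-[6-ethoxy-2-hydroxy-3-methyl-4-(triisopropylsilyloxy)benzyl]-2,4,6-trimethoxy-5-methylphenyl]butan-1-one
Product: 22 1-[3-(6-ethoxy-2,4-dihydroxy-3-methylbenzyl)-2,4,6-trimethoxy-5-methylphenyl]butan-1-one
Conditions: Bu4NF, AcOH, THF, 0 °C
Reagents that add atoms: none
Why: Fluoride cleavage of an aryl silyl ether, driven by the Si–F bond; the acetic acid buffer keeps the electron-rich resorcinol protonated, and the alkyl ethers and the ketone are inert.

Step 8
Reactants: 22 1-[3-(6-ethoxy-2,4-dihydroxy-3-methylbenzyl)-2,4,6-trimethoxy-5-methylphenyl]butan-1-one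
Product: 23 1-[3-(3-acetyl-2-ethoxy-4,6-dihydroxy-5-methylbenzyl)-2,4,6-trimethoxy-5-methylphenyl]butan-1-one
Conditions: Ac2O (1.2 equiv), BF3·OEt2, dioxane, rt; then aq. MeOH, 50 °C
Reagents that add atoms: acetic anhydride CC(=O)OC(C)=O
Why: Friedel–Crafts C-acylation of a phloroglucinol-type ring: C5′ is the only aromatic C–H of 22 and lies between OH and OEt, the product is held as a BF2 chelate of the ortho-hydroxy ketone that resists further acylation, and warm aqueous methanol hydrolyses the chelate and any aryl acetate.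

Step 9
Reactants: 23 1-[3-(3-acetyl-2-ethoxy-4,6-dihydroxy-5-methylbenzyl)-2,4,6-trimethoxy-5-methylphenyl]butan-1-one
Product: 24 1-[3-(3-acetyl-2,4,6-trihydroxy-5-methylbenzyl)-2,6-dihydroxy-4-methoxy-5-methylphenyl]butan-1-one (CNP0258463.0)
Conditions: BCl3 (1 M in CH2Cl2, 10 equiv), CH2Cl2, −78 °C → rt; H2O
Reagents that add atoms: none
Why: Chelation-assisted ether cleavage by BCl3 (ortho-dealkylation of aryl ketones): the two methoxy groups beside the butanoyl group and the ethoxy group beside the acetyl group can each close a six-membered O–B–O chelate with their carbonyl, from which chloride removes the alkyl group, whereas the ring A methoxy para to the ketone cannot chelate and should remain.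

**Compound list**
1 | 2,4,6-trimethoxytoluene | COc1cc(OC)c(C)c(OC)c1 | starting material
2 | butyryl chloride | CCCC(Cl)=O | starting material
3 | 1-(2,4,6-trimethoxy-3-methylphenyl)butan-1-one | CCCC(=O)c1c(OC)cc(OC)c(C)c1OC | intermediate
4 | 3-butanoyl-2,4,6-trimethoxy-5-methylbenzaldehyde | CCCC(=O)c1c(OC)c(C=O)c(OC)c(C)c1OC | intermediate
5 | Meldrum's acid (2,2-dimethyl-1,3-dioxane-4,6-dione) | CC1(C)OC(=O)CC(=O)O1 | starting material
6 | 5-(3-butanoyl-2,4,6-trimethoxy-5-methylbenzylidene)-2,2-dimethyl-1,3-dioxane-4,6-dione | CCCC(=O)c1c(OC)c(C=C2C(=O)OC(C)(C)OC2=O)c(OC)c(C)c1OC | intermediate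
7 | 5-(3-butanoyl-2,4,6-trimethoxy-5-methylbenzyl)-2,2-dimethyl-1,3-dioxane-4,6-dione | CCCC(=O)c1c(OC)c(CC2C(=O)OC(C)(C)OC2=O)c(OC)c(C)c1OC | intermediate
8 | 3-(3-butanoyl-2,4,6-trimethoxy-5-methylphenyl)propanoic acid | CCCC(=O)c1c(OC)c(CCC(=O)O)c(OC)c(C)c1OC | intermediate
9 | ethoxyacetylene | C#COCC | starting material
10 | 3-(3-butanoyl-2,4,6-trimethoxy-5-methylphenyl)propanoyl chloride | CCCC(=O)c1c(OC)c(CCC(=O)Cl)c(OC)c(C)c1OC | intermediate
11 | 3-(3-butanoyl-2,4,6-trimethoxy-5-methylphenyl)prop-1-en-1-one (aldoketene) | CCCC(=O)c1c(OC)c(CC=C=O)c(OC)c(C)c1OC | intermediate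
12 | rac-4-(3-butanoyl-2,4,6-trimethoxy-5-methylbenzyl)-3-ethoxycyclobut-2-en-1-one | CCOC1=CC(=O)C1Cc1c(OC)c(C)c(OC)c(C(=O)CCC)c1OC | intermediate
13 | ethyl acetate | CCOC(C)=O | starting material
14 | lithium 1,1-dibromoprop-1-en-2-olate | CC(O[Li])=C(Br)Br | intermediate
15 | lithium prop-1-yn-1-olate | CC#CO[Li] | intermediate
16 | triisopropyl(prop-1-yn-1-yloxy)silane | CC#CO[Si](C(C)C)(C(C)C)C(C)C | intermediate
17 | (3Z)-5-(3-butanoyl-2,4,6-trimethoxy-5-methylphenyl)-3-ethoxypenta-1,3-dien-1-one | O=C=C/C(OCC)=C/Cc1c(OC)c(C)c(OC)c(C(=O)CCC)c1OC | intermediate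
18 | rac-4-[(Z)-3-(3-butanoyl-2,4,6-trimethoxy-5-methylphenyl)-1-ethoxyprop-1-en-1-yl]-2-methyl-3-(triisopropylsilyloxy)cyclobut-2-en-1-one | O=C1C(C)=C(O[Si](C(C)C)(C(C)C)C(C)C)C1/C(OCC)=C/Cc2c(OC)c(C)c(OC)c(C(=O)CCC)c2OC | intermediate
19 | (3E,5Z)-7-(3-butanoyl-2,4,6-trimethoxy-5-methylphenyl)-5-ethoxy-2-methyl-3-(triisopropylsilyloxy)hepta-1,3,5-trien-1-one | O=C=C(C)/C(O[Si](C(C)C)(C(C)C)C(C)C)=C\C(OCC)=C\Cc1c(OC)c(C)c(OC)c(C(=O)CCC)c1OC | intermediate
20 | rac-6-(3-butanoyl-2,4,6-trimethoxy-5-methylbenzyl)-5-ethoxy-2-methyl-3-(triisopropylsilyloxy)cyclohexa-2,4-dien-1-one | O=C1C(C)=C(O[Si](C(C)C)(C(C)C)C(C)C)C=C(OCC)C1Cc2c(OC)c(C)c(OC)c(C(=O)CCC)c2OC | intermediate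
21 | 1-[3-[6-ethoxy-2-hydroxy-3-methyl-4-(triisopropylsilyloxy)benzyl]-2,4,6-trimethoxy-5-methylphenyl]butan-1-one | CCCC(=O)c1c(OC)c(C)c(OC)c(Cc2c(O)c(C)c(O[Si](C(C)C)(C(C)C)C(C)C)cc2OCC)c1OC | intermediate
22 | 1-[3-(6-ethoxy-2,4-dihydroxy-3-methylbenzyl)-2,4,6-trimethoxy-5-methylphenyl]butan-1-one | CCCC(=O)c1c(OC)c(C)c(OC)c(Cc2c(O)c(C)c(O)cc2OCC)c1OC | intermediate
23 | 1-[3-(3-acetyl-2-ethoxy-4,6-dihydroxy-5-methylbenzyl)-2,4,6-trimethoxy-5-methylphenyl]butan-1-one | CCCC(=O)c1c(OC)c(C)c(OC)c(Cc2c(O)c(C)c(O)c(C(C)=O)c2OCC)c1OC | intermediate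
24 | 1-[3-(3-acetyl-2,4,6-trihydroxy-5-methylbenzyl)-2,6-dihydroxy-4-methoxy-5-methylphenyl]butan-1-one | CCCC(=O)c1c(O)c(C)c(OC)c(Cc2c(O)c(C)c(O)c(C(C)=O)c2O)c1O | target

**Step count**
Total: 9 steps. Longest linear sequence: 8 steps (1, 2, 3, 4, 6, 7, 8, 9) from 2,4,6-trimethoxytoluene; step 5 is a one-step side branch.

**Steps most likely to fail**

Step 6 (benzannulation). The donor-stabilized cyclobutenone may open too slowly at temperatures the siloxyalkyne tolerates. Vinylketene 17 may then be lost by dimerization or by acylating the product phenol before the ynol ether intercepts it, and 16 may isomerize to a silylketene. The fallback joins the two rings by Friedel–Crafts benzylation; it sets out from aldehyde 4 and comes back at diol 22. Aldehyde 4 is reduced chemoselectively (NaBH4, MeOH, −40 °C; the doubly flanked ketone reacts far more slowly) to 1-[3-(hydroxymethyl)-2,4,6-trimethoxy-5-methylphenyl]butan-1-one F1. Commercial 2,4,6-trihydroxytoluene is mono-etherified at its unhindered hydroxyl, para to the methyl group, with HCl-saturated ethanol to give 5-ethoxy-2-methylbenzene-1,3-diol F2. Under catalytic TsOH in CH2Cl2, the methoxy-stabilized benzyl cation from F1 alkylates an excess of F2 at one of its two equivalent ring positions, which gives 22.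

Step 9 (triple dealkylation). Once the first boron chelate has formed at each ketone, cleavage of the second flanking ether may stall. Alternatively the ring A methoxy para to the ketone may be lost, because its two neighbours twist it out of the ring plane and make it more basic than an ordinary anisole oxygen. The fallback moves the ether cleavage to the simple ketone and joins two free phenols; it sets out from ketone 3 and comes back at target 24. Ketone 3 is treated with BCl3 (CH2Cl2, −78 °C → rt); there the para methoxy has a free neighbour, lies in the ring plane and is the least basic ether, so the product should be 1-(2,6-dihydroxy-4-methoxy-3-methylphenyl)butan-1-one F3. Commercial 2,4,6-trihydroxytoluene is C-acetylated (Ac2O, BF3·OEt2) to 1-(2,4,6-trihydroxy-3-methylphenyl)ethan-1-one F4. A Mannich reaction (aq. CH2O, Me2NH, EtOH) at its one free ring carbon gives 1-[3-[(dimethylamino)methyl]-2,4,6-trihydroxy-5-methylphenyl]ethan-1-one F5. Heating F5 with an excess of F3 and NaOAc in dioxane at 100 °C expels the amine, and the ortho-quinone methide is captured by the single free ring carbon of F3 to give 24.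

Step 8 (C-acetylation). The acylium ion may attack the benzyl-bearing carbon C1′ and expel the ring A benzyl cation, which would cut the methylene bridge. The reaction may also stop at an aryl acetate, or acylation may occur at the enol of the butanoyl group. The fallback replaces the electrophilic acylation by a cross-coupling; it sets out from diol 22 and comes back at ketone 23. Iodination at the only free ring position (N-iodosuccinimide, MeCN, 0 °C) gives 1-[3-(2-ethoxy-4,6-dihydroxy-3-iodo-5-methylbenzyl)-2,4,6-trimethoxy-5-methylphenyl]butan-1-one F6. Stille coupling with tributyl(1-ethoxyvinyl)stannane (PdCl2(PPh3)2, dioxane, 90 °C) gives 1-[3-[2-ethoxy-3-(1-ethoxyvinyl)-4,6-dihydroxy-5-methylbenzyl]-2,4,6-trimethoxy-5-methylphenyl]butan-1-one F7. Hydrolysis of the enol ether with 1 M HCl in THF gives 23.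

**Further compounds**
F1 | step 6 | 1-[3-(hydroxymethyl)-2,4,6-trimethoxy-5-methylphenyl]butan-1-one | CCCC(=O)c1c(OC)c(CO)c(OC)c(C)c1OC
F2 | step 6 | 5-ethoxy-2-methylbenzene-1,3-diol | CCOc1cc(O)c(C)c(O)c1
F3 | step 9 | 1-(2,6-dihydroxy-4-methoxy-3-methylphenyl)butan-1-one | CCCC(=O)c1c(O)cc(OC)c(C)c1O
F4 | step 9 | 1-(2,4,6-trihydroxy-3-methylphenyl)ethan-1-one | CC(=O)c1c(O)cc(O)c(C)c1O
F5 | step 9 | 1-[3-[(dimethylamino)methyl]-2,4,6-trihydroxy-5-methylphenyl]ethan-1-one | CC(=O)c1c(O)c(CN(C)C)c(O)c(C)c1O
F6 | step 8 | 1-[3-(2-ethoxy-4,6-dihydroxy-3-iodo-5-methylbenzyl)-2,4,6-trimethoxy-5-methylphenyl]butan-1-one | CCCC(=O)c1c(OC)c(C)c(OC)c(Cc2c(O)c(C)c(O)c(I)c2OCC)c1OC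
F7 | step 8 | 1-[3-[2-ethoxy-3-(1-ethoxyvinyl)-4,6-dihydroxy-5-methylbenzyl]-2,4,6-trimethoxy-5-methylphenyl]butan-1-one | CCCC(=O)c1c(OC)c(C)c(OC)c(Cc2c(O)c(C)c(O)c(C(=C)OCC)c2OCC)c1OC
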